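**Plan**

- Retrosynthesis: the nine O-protecting groups are removed last; the flavanone C4 ketone is traced back to a C4 methyl ether; the flavanone pyran ring is then cut at O1–C2 and C3–C4; finally the bond between taxifolin C8 and the styryl carbon is cut.
- Enabling feature: O1–C2 and C3–C4 of the flavanone enclose a trans-1,2-diarylethane unit (catechol ring on C2, ring A of the taxifolin unit on C3), which is an (E)-stilbene, while ring A, O1 and C4 of the flavanone make up a 1-methoxy ortho-quinone methide.
- Forward: both taxifolin rings are bought intact. C8 is iodinated, the taxifolin oxygens are changed from benzyl ethers to benzyl carbonates, and a Heck reaction attaches the styryl arm. The only new ring, the flavanone pyran ring, closes in the three-component cycloaddition; C4 oxidation and hydrogenolysis finish.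
- The carbonates make ring A of the taxifolin unit electron-poor, so the cycloaddition builds its positive charge next to the catechol ring; this fixes the C3-to-C8 linkage.
- Stereochemistry: taxifolin C2/C3 come from (+)-taxifolin. Flavanone C2/C3 trans comes from the E alkene and is also the stable arrangement once C3 is alpha to the ketone. The C2 face is set by a chiral Brønsted acid, with the minor diastereomer removed by chromatography.

Key step: step 8

Remark: the C4 methoxy centre of the cycloadduct is written in its all-equatorial (2,4-cis) form; either C4 epimer can be carried on, because this centre becomes the ketone.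
Remark: which antipode of the acid is matched with the (2R,3R) unit cannot be derived in advance; whichever one delivers the drawn C2 configuration is taken.

**Route**

Step 1
Reactants: 1 (+)-taxifolin
Product: 2 (2R,3R)-5,7,3',4'-tetra-O-benzyltaxifolin
Conditions: BnBr (4.4 equiv), K2CO3, DMF, rt
Reagents that add atoms: benzyl bromide, BrCc1ccccc1
Why: Williamson etherification alkylates the four phenols (the chelated O5–H last) while the secondary C3 alcohol is not deprotonated by K2CO3, and room temperature limits base-induced ring opening, so no stereocentre is touched.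

Step 2
Reactants: 2 (2R,3R)-5,7,3',4'-tetra-O-benzyltaxifolin
Product: 3 (2R,3R)-8-iodo-5,7,3',4'-tetra-O-benzyltaxifolin
Conditions: NIS (1.1 equiv), TFA (cat.), CH2Cl2/MeCN, 0 °C to rt, dark
Reagents that add atoms: N-iodosuccinimide, O=C1CCC(=O)N1I
Why: Electrophilic aromatic iodination of the phloroglucinol-type ring A should go to C8 once O5 is alkylated, since C8 is para to O5 and less hindered than C6 between two benzyloxy groups, and ring A reacts faster than the catechol ring.

Step 3
Reactants: 3 (2R,3R)-8-iodo-5,7,3',4'-tetra-O-benzyltaxifolin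
Product: 4 (2R,3R)-8-iodotaxifolin
Conditions: BCl3 (1 M in CH2Cl2, 8 equiv), C6HMe5 (12 equiv), CH2Cl2, −78 °C; MeOH quench
Reagents that add atoms: none
Why: Lewis-acid cleavage of aryl benzyl ethers with BCl3, with pentamethylbenzene trapping the benzyl cations by Friedel–Crafts alkylation, works at −78 °C and leaves the aryl iodide intact, which hydrogenolysis would not.

Step 4
Reactants: 4 (2R,3R)-8-iodotaxifolin
Product: 5 (2R,3R)-8-iodotaxifolin 3,5,7,3',4'-pentakis(benzyl carbonate)
Conditions: CbzCl (8 equiv), pyridine, DMAP (cat.), CH2Cl2, 0 °C to rt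
Reagents that add atoms: benzyl chloroformate, O=C(Cl)OCc1ccccc1
Why: DMAP-catalysed acylation of the four phenols and the C3 alcohol with a chloroformate gives carbonates that turn ring A from electron-rich to electron-poor, withstand acid and DDQ, and are later removed by hydrogenolysis.

Step 5
Reactants: 6 3,4-bis(benzyloxy)benzaldehyde
Product: 7 3,4-bis(benzyloxy)styrene
Conditions: Ph3PCH3Br, KOtBu, THF, 0 °C to rt
Reagents that add atoms: methyltriphenylphosphonium bromide, C[P+](c1ccccc1)(c1ccccc1)c1ccccc1.[Br-]
Why: Wittig methylenation of an aromatic aldehyde with a non-stabilised ylide is reliable and tolerates benzyl ethers.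

Step 6
Reactants: 5 (2R,3R)-8-iodotaxifolin 3,5,7,3',4'-pentakis(benzyl carbonate); 7 3,4-bis(benzyloxy)styrene
Product: 8 (2R,3R)-8-[(E)-2-(3,4-bis(benzyloxy)phenyl)ethenyl]taxifolin 3,5,7,3',4'-pentakis(benzyl carbonate)
Conditions: Pd(OAc)2 (10 mol %), Bu4NCl, NaHCO3, DMF, 70 °C
Reagents that add atoms: none
Why: In this Mizoroki–Heck reaction under ligand-free Jeffery conditions the electron-poor aryl iodide adds readily to zerovalent palladium, insertion into the terminal styrene and syn beta-hydride elimination give the E alkene, and solid NaHCO3 is too weak a base to cleave aryl carbonates or enolise C3.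

Step 7
Reactants: 9 2,4,6-trihydroxybenzaldehyde
Product: 10 2-hydroxy-4,6-bis(benzyloxy)benzaldehyde
Conditions: BnBr (2.05 equiv), K2CO3, DMF, 0 °C to rt
Reagents that add atoms: benzyl bromide, BrCc1ccccc1
Why: In this Williamson etherification the hydroxyl hydrogen-bonded to the formyl group is the least nucleophilic, so two equivalents of BnBr should alkylate O4 and one ortho oxygen only.

Step 8
Reactants: 8 (2R,3R)-8-[(E)-2-(3,4-bis(benzyloxy)phenyl)ethenyl]taxifolin 3,5,7,3',4'-pentakis(benzyl carbonate); 10 2-hydroxy-4,6-bis(benzyloxy)benzaldehyde (1.5 equiv); 11 trimethyl orthoformate (3 equiv)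
Product: 14 (2S,3S,4S)-4-methoxyflavan cycloadduct linked C3 to C8 of the taxifolin pentacarbonate, via dimethyl acetal 12 (not isolated), via oxocarbenium ion 13 (not isolated)
Conditions: 3,3'-bis(2,4,6-triisopropylphenyl)-BINOL N-triflylphosphoramide (10 mol %, in the antipode that leads to the 2S flavan), 5 Å MS, CH2Cl2, −20 °C to rt, slow addition of 10
Reagents that add atoms: none
Why: Proposed new method: aldehyde 10 is acetalised by 11 to 12, the acid ionises 12 to the oxocarbenium ion 13 (an O-protonated 1-methoxy ortho-quinone methide), the alkene carbon of 8 that carries taxifolin ring A attacks the cationic carbon (C3–C4), and the phenol oxygen then collapses onto the benzylic cation beside the 3,4-bis(benzyloxy)phenyl ring (O1–C2). The closest known reaction type is the acid-catalysed three-component chroman synthesis from salicylaldehydes, orthoformates and styrenes, an inverse-electron-demand hetero-Diels–Alder reaction of alkoxy ortho-quinone methides, here extended to a 1,2-diaryl alkene and to a chiral acid. The pyran ring closes as an asynchronous suprafacial [4+2] process, C–C bond first and the six-membered C–O closure second. C2/C3 trans follows from suprafacial transfer of the E geometry, the C2 face from the chiral phosphoramide anion that holds 13 through its phenol O–H (minor diastereomer removed by chromatography), and C4 from the preference for an equatorial methoxy group, a centre erased in step 9. The decisive requirement is regiochemistry: with carbonates on O5 and O7 and the C4 ketone, ring A of the taxifolin unit is a poor cation-stabilising group, so charge develops beside the para-benzyloxy ring and not beside ring A, as it would if ring A carried ethers. Slow addition of 10 keeps the electron-rich acetal dilute and suppresses its Friedel–Crafts self-condensation.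

Step 9
Reactants: 14 (2S,3S,4S)-4-methoxyflavan cycloadduct
Product: 15 5,7,3',4'-tetra-O-benzyl derivative of the target, with its (2R,3R)-taxifolin unit as the pentakis(benzyl carbonate)
Conditions: DDQ (1.5 equiv), CH2Cl2/H2O (10:1), 0 °C to rt
Reagents that add atoms: water, O
Why: DDQ oxidation of an electron-rich benzylic ether (the mechanism of oxidative para-methoxybenzyl ether cleavage) should abstract the axial C4 hydride, activated by the methoxy group and the trioxygenated ring A, and hydrolysis of the cation releases methanol and the ketone, leaving C2 untouched and C3 in the thermodynamically preferred trans arrangement.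

Step 10
Reactants: 15 protected biflavanone
Product: 16 target
Conditions: H2 (1 atm), Pd/C (10 %), THF/MeOH, rt
Reagents that add atoms: none
Why: Catalytic hydrogenolysis cleaves the four benzyl ethers and the five benzyl carbonates (which lose CO2) under neutral conditions that should neither epimerise C2/C3 of either unit nor reduce the hydrogen-bonded aryl ketones.

**Compound list**

1 | (+)-taxifolin, (2R,3R) | O=C1c2c(O)cc(O)cc2O[C@H](c2ccc(O)c(O)c2)[C@H]1O | starting material
2 | (2R,3R)-5,7,3',4'-tetra-O-benzyltaxifolin | O=C1c2c(OCc3ccccc3)cc(OCc3ccccc3)cc2O[C@H](c2ccc(OCc3ccccc3)c(OCc3ccccc3)c2)[C@H]1O | intermediate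
3 | (2R,3R)-8-iodo-5,7,3',4'-tetra-O-benzyltaxifolin | O=C1c2c(OCc3ccccc3)cc(OCc3ccccc3)c(I)c2O[C@H](c2ccc(OCc3ccccc3)c(OCc3ccccc3)c2)[C@H]1O | intermediate
4 | (2R,3R)-8-iodotaxifolin | O=C1c2c(O)cc(O)c(I)c2O[C@H](c2ccc(O)c(O)c2)[C@H]1O | intermediate
5 | (2R,3R)-8-iodotaxifolin 3,5,7,3',4'-pentakis(benzyl carbonate) | O=C1c2c(OC(=O)OCc3ccccc3)cc(OC(=O)OCc3ccccc3)c(I)c2O[C@H](c2ccc(OC(=O)OCc3ccccc3)c(OC(=O)OCc3ccccc3)c2)[C@H]1OC(=O)OCc1ccccc1 | intermediate
6 | 3,4-bis(benzyloxy)benzaldehyde | O=Cc1ccc(OCc2ccccc2)c(OCc2ccccc2)c1 | starting material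
7 | 3,4-bis(benzyloxy)styrene | C=Cc1ccc(OCc2ccccc2)c(OCc2ccccc2)c1 | intermediate
8 | (2R,3R)-8-[(E)-2-(3,4-bis(benzyloxy)phenyl)ethenyl]taxifolin 3,5,7,3',4'-pentakis(benzyl carbonate) | O=C1c2c(OC(=O)OCc3ccccc3)cc(OC(=O)OCc3ccccc3)c(/C=C/c3ccc(OCc4ccccc4)c(OCc4ccccc4)c3)c2O[C@H](c2ccc(OC(=O)OCc3ccccc3)c(OC(=O)OCc3ccccc3)c2)[C@H]1OC(=O)OCc1ccccc1 | intermediate
9 | 2,4,6-trihydroxybenzaldehyde | O=Cc1c(O)cc(O)cc1O | starting material
10 | 2-hydroxy-4,6-bis(benzyloxy)benzaldehyde | O=Cc1c(O)cc(OCc2ccccc2)cc1OCc1ccccc1 | intermediate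
11 | trimethyl orthoformate | COC(OC)OC | starting material
12 | 3,5-bis(benzyloxy)-2-(dimethoxymethyl)phenol (dimethyl acetal of 10) | COC(OC)c1c(O)cc(OCc2ccccc2)cc1OCc1ccccc1 | intermediate (not isolated)
13 | O-methyl oxocarbenium ion of 10 (O-protonated 1-methoxy ortho-quinone methide) | C[O+]=Cc1c(O)cc(OCc2ccccc2)cc1OCc1ccccc1 | intermediate (not isolated)
14 | (2S,3S,4S)-5,7-bis(benzyloxy)-2-[3,4-bis(benzyloxy)phenyl]-4-methoxyflavan (2,3-trans, 3,4-trans), linked C3 to C8 of (2R,3R)-taxifolin pentakis(benzyl carbonate) | CO[C@@H]1c2c(OCc3ccccc3)cc(OCc3ccccc3)cc2O[C@H](c2ccc(OCc3ccccc3)c(OCc3ccccc3)c2)[C@H]1c1c(OC(=O)OCc3ccccc3)cc(OC(=O)OCc3ccccc3)c2c1O[C@H](c1ccc(OC(=O)OCc3ccccc3)c(OC(=O)OCc3ccccc3)c1)[C@@H](OC(=O)OCc1ccccc1)C2=O | intermediate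
15 | 5,7,3',4'-tetra-O-benzyl derivative of the target, with its (2R,3R)-taxifolin unit as the pentakis(benzyl carbonate) | O=C1c2c(OCc3ccccc3)cc(OCc3ccccc3)cc2O[C@H](c2ccc(OCc3ccccc3)c(OCc3ccccc3)c2)[C@H]1c1c(OC(=O)OCc3ccccc3)cc(OC(=O)OCc3ccccc3)c2c1O[C@H](c1ccc(OC(=O)OCc3ccccc3)c(OC(=O)OCc3ccccc3)c1)[C@@H](OC(=O)OCc1ccccc1)C2=O | intermediate
16 | target | O=C1c2c(O)cc(O)cc2O[C@H](c2ccc(O)c(O)c2)[C@H]1c1c(O)cc(O)c2c1O[C@H](c1ccc(O)c(O)c1)[C@@H](O)C2=O | target

**Step count and risks**

Total steps: 10. Longest linear sequence: 8 (steps 1, 2, 3, 4, 6, 8, 9, 10).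

Steps most likely to fail:

1. Step 8 (bears the label). The stabilised oxocarbenium ion may add too slowly to the hindered, weakly nucleophilic stilbene. It may instead alkylate electron-rich arenes, and the chiral anion may discriminate the two alkene faces poorly. The fallback uses known chemistry and a more electrophilic, methoxy-free ortho-quinone methide. It sets out from aldehyde 10, which is reduced (NaBH4, THF/MeOH, 0 °C) to 3,5-bis(benzyloxy)-2-(hydroxymethyl)phenol F1. Under catalytic camphorsulfonic acid (CH2Cl2, 0 °C) F1 loses water to the parent ortho-quinone methide and undergoes the established hetero-Diels–Alder addition to stilbene 8. This should give the 2,3-trans flavan with a C4 methylene group; its (2S,3R) diastereomer, the C4-unsubstituted flavan F2, is separated by chromatography from the (2R,3S) isomer. DDQ in CH2Cl2/MeOH then methoxylates C4 of F2 trans to the C3 aryl group, the known oxidative C4 functionalisation of benzylated flavans, and the route is rejoined at 14.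

2. Step 9. Hydride abstraction may occur at C2–H of the flavan unit or at benzyl ether methylenes instead of C4, or the hindered C4–H may react sluggishly and the cation may lose H3. The fallback sets out from 14. The C4 methoxy group is exchanged for hydroxyl by acid-catalysed solvolysis through the ring-A-stabilised C4 cation (TsOH·H2O cat., THF/H2O, rt), giving the (2S,3S,4S)-flavan-4-ol F3. Dess–Martin periodinane (CH2Cl2, rt) then oxidises F3 to the ketone, and the route is rejoined at 15.

3. Step 6. Insertion at the di-ortho-substituted arylpalladium species may be slow, leading to dehalogenation. The base at 70 °C may also erode the aryl carbonates or open the dihydroflavonol ring, which would epimerise C2/C3. The fallback avoids base and sets out from aldehyde 6. Takai-type chromium-mediated stannylolefination (Bu3SnCHBr2, CrCl2, LiI, THF/DMF, rt) should give (E)-tributyl[2-(3,4-bis(benzyloxy)phenyl)ethenyl]stannane F4. Stille coupling of F4 with iodide 5 (Pd2(dba)3, AsPh3, CuI, DMF, 50 °C) rejoins the route at 8.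

**Further compounds**

F1 | step 8 | 3,5-bis(benzyloxy)-2-(hydroxymethyl)phenol | OCc1c(O)cc(OCc2ccccc2)cc1OCc1ccccc1
F2 | step 8 | (2S,3R)-5,7-bis(benzyloxy)-2-[3,4-bis(benzyloxy)phenyl]flavan (C4 methylene, 2,3-trans) linked C3 to C8 of (2R,3R)-taxifolin pentakis(benzyl carbonate) | C1c2c(OCc3ccccc3)cc(OCc3ccccc3)cc2O[C@H](c2ccc(OCc3ccccc3)c(OCc3ccccc3)c2)[C@H]1c1c(OC(=O)OCc3ccccc3)cc(OC(=O)OCc3ccccc3)c2c1O[C@H](c1ccc(OC(=O)OCc3ccccc3)c(OC(=O)OCc3ccccc3)c1)[C@@H](OC(=O)OCc1ccccc1)C2=O
F3 | step 9 | (2S,3S,4S)-flavan-4-ol corresponding to 14 (hydroxyl in place of methoxy at C4) | O[C@@H]1c2c(OCc3ccccc3)cc(OCc3ccccc3)cc2O[C@H](c2ccc(OCc3ccccc3)c(OCc3ccccc3)c2)[C@H]1c1c(OC(=O)OCc3ccccc3)cc(OC(=O)OCc3ccccc3)c2c1O[C@H](c1ccc(OC(=O)OCc3ccccc3)c(OC(=O)OCc3ccccc3)c1)[C@@H](OC(=O)OCc1ccccc1)C2=O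
F4 | step 6 | (E)-tributyl[2-(3,4-bis(benzyloxy)phenyl)ethenyl]stannane | CCCC[Sn](CCCC)(CCCC)/C=C/c1ccc(OCc2ccccc2)c(OCc2ccccc2)c1
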